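**Plan**

1. Numbering used below: side chain C-1′ (CH2 on the quinone ring) to C-10′ (exocyclic =CH); C-11′ is the lactone ring carbon that carries this alkene, C-14′ the ring CH–O that carries the isopropenyl group.
2. Retrosynthetic cuts, in order: the second C=O of the six-membered carbocycle (back to a 2,6-dialkylphenol), the lactone acyl–O bond to C-14′ (back to a silyloxy methyl ester), the C-8′–C-7′ bond, then C-10′=C-11′ and C-11′–C-12′ in the left half, and aryl–C-1′, C-1′–C-2′, C-3′–CH3 and C-7′–I in the right half.
3. Feature that allows the key event: C-8′ is an unbranched primary sp3 CH2 without stereocentre, insulated by C-9′ from the enoate, and C-7′ is the methyl-bearing sp2 carbon of the 6′E alkene, so the bond can be made by a stereoretentive B-alkyl Suzuki–Miyaura coupling of a primary alkylboronate with an (E)-2-iodoalkene. The six-membered lactone is kept open during it, because its ring C–O bond is allylic to the isopropenyl group and would ionise with zerovalent palladium.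
4. Forward: left half (steps 1–7), right half (steps 8–13), chain joined at C-8′–C-7′ (step 14), then the lactone ring is closed (step 15), and last the benzene ring is oxidised to the quinone ring (step 16).
5. Stereochemistry: C-14′ (R) from a CBS reduction of the isopropenyl ketone; 10′Z from a Still–Gennari olefination; 6′E from syn-hydrozirconation/iodinolysis, carried through the coupling with retention; 2′E from syn-carboalumination.

Key step: step 14

**Route**

Step 1
Reactants: 1 3-bromopropanoyl chloride; 2 prop-1-en-2-ylmagnesium bromide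
Product: 4 5-bromo-2-methylpent-1-en-3-one, via isopropenylzinc chloride 3 (not isolated)
Conditions: ZnCl2, THF, 0 °C; then Pd(PPh3)4 (3 mol %), 1, 0 → 23 °C
Reagents that add atoms: zinc chloride, Cl[Zn]Cl (its zinc and chloride stay in intermediate 3 and do not reach 4)
Why: Negishi acylation: the alkenylzinc made by Mg-to-Zn exchange is acylated by the acid chloride under zerovalent palladium catalysis, without the basic conditions that would eliminate HBr from the β-bromo ketone and without touching the primary bromide.

Step 2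
Reactants: 4 5-bromo-2-methylpent-1-en-3-one
Product: 5 (3R)-5-bromo-2-methylpent-1-en-3-ol
Conditions: (S)-2-methyl-CBS-oxazaborolidine (20 mol %), catecholborane, toluene, −78 °C; aq. work-up
Reagents that add atoms: none
Why: Corey–Bakshi–Shibata reduction: the (S)-oxazaborolidine should treat the α-branched isopropenyl group as the large substituent and deliver hydride to the Si face, setting the (R) carbinol centre, while catecholborane at low temperature avoids hydroboration of the alkene.

Step 3
Reactants: 5 (3R)-5-bromo-2-methylpent-1-en-3-ol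
Product: 6 tert-butyl{[(3R)-5-bromo-2-methylpent-1-en-3-yl]oxy}dimethylsilane
Conditions: TBSOTf, 2,6-lutidine, CH2Cl2, −78 °C
Reagents that add atoms: tert-butyldimethylsilyl trifluoromethanesulfonate, CC(C)(C)[Si](C)(C)OS(=O)(=O)C(F)(F)F
Why: Silyl ether formation: this keeps the δ-hydroxy group from lactonising onto the ester that is introduced next, and the fast low-temperature silylation leaves the primary bromide untouched.

Step 4
Reactants: 6 tert-butyl{[(3R)-5-bromo-2-methylpent-1-en-3-yl]oxy}dimethylsilane; 7 methyl 2-[bis(2,2,2-trifluoroethoxy)phosphoryl]acetate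
Product: 9 methyl (5R)-2-[bis(2,2,2-trifluoroethoxy)phosphoryl]-5-[(tert-butyldimethylsilyl)oxy]-6-methylhept-6-enoate, via sodium phosphonoacetate 8 (not isolated)
Conditions: NaH, DMF, 0 °C; then 6, NaI (10 mol %), 23 → 45 °C
Reagents that add atoms: sodium hydride, [Na+].[H-] (sodium appears in intermediate 8 only)
Why: SN2 C-alkylation of a stabilised phosphonoacetate anion with an unhindered primary bromide (malonate-type alkylation); the new α-centre forms as both epimers, which is irrelevant because it becomes sp2 in step 7.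

Step 5
Reactants: 10 3,3-diethoxyprop-1-ene
Product: 11 2-(3,3-diethoxypropyl)-4,4,5,5-tetramethyl-1,3,2-dioxaborolane
Conditions: pinacolborane, [Ir(cod)Cl]2 (1.5 mol %), Ph2PCH2CH2PPh2 (3 mol %), CH2Cl2, 23 °C
Reagents that add atoms: pinacolborane, [H]B1OC(C)(C)C(C)(C)O1
Why: Iridium-catalysed anti-Markovnikov hydroboration of a monosubstituted alkene, which places boron on the terminal carbon that will become C-8′.

Step 6
Reactants: 11 2-(3,3-diethoxypropyl)-4,4,5,5-tetramethyl-1,3,2-dioxaborolane
Product: 12 3-(4,4,5,5-tetramethyl-1,3,2-dioxaborolan-2-yl)propanal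
Conditions: 2 M HCl, THF, 0 → 23 °C; used crude
Reagents that add atoms: water, O
Why: Acid-catalysed acetal hydrolysis, to which the pinacol boronate is inert; the β-boryl aldehyde is taken on without purification.

Step 7
Reactants: 9 methyl (5R)-2-[bis(2,2,2-trifluoroethoxy)phosphoryl]-5-[(tert-butyldimethylsilyl)oxy]-6-methylhept-6-enoate; 12 3-(4,4,5,5-tetramethyl-1,3,2-dioxaborolan-2-yl)propanal
Product: 14 methyl (2Z)-2-[(3R)-3-[(tert-butyldimethylsilyl)oxy]-4-methylpent-4-en-1-yl]-5-(4,4,5,5-tetramethyl-1,3,2-dioxaborolan-2-yl)pent-2-enoate, via potassium phosphonate salt 13 (not isolated)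
Conditions: KN(SiMe3)2, 18-crown-6, THF, −78 °C; then 12, −78 °C
Reagents that add atoms: potassium hexamethyldisilazide, C[Si](C)(C)[N-][Si](C)(C)C.[K+] (potassium appears in intermediate 13 only)
Why: Still–Gennari variant of the Horner–Wadsworth–Emmons olefination: the electron-poor trifluoroethyl phosphonate with a dissociated potassium counter-ion eliminates fast from the kinetic adduct, which should place the ester cis to the new chain (10′Z).

Step 8
Reactants: 15 pent-3-yn-1-ol
Product: 16 pent-3-yn-1-yl 4-methylbenzenesulfonate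
Conditions: TsCl, Et3N, DMAP (5 mol %), CH2Cl2, 0 °C
Reagents that add atoms: 4-methylbenzenesulfonyl chloride, Cc1ccc(cc1)S(Cl)(=O)=O
Why: Sulfonylation of a primary alcohol to turn it into a leaving group for the acetylide displacement.

Step 9
Reactants: 16 pent-3-yn-1-yl 4-methylbenzenesulfonate; 17 lithium acetylide–ethane-1,2-diamine complex
Product: 18 hepta-1,5-diyne
Conditions: DMSO, 15 → 23 °C
Reagents that add atoms: none
Why: SN2 alkylation of an acetylide with a primary tosylate in a dipolar aprotic solvent, which gives the diyne with one terminal and one methyl-capped alkyne.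

Step 10
Reactants: 18 hepta-1,5-diyne
Product: 21 (2E)-3-methyloct-2-en-6-yn-1-ol, via alkenylalane 19 (not isolated), via lithium alkenylaluminate 20 (not isolated)
Conditions: Me3Al (2 equiv), Cp2ZrCl2 (25 mol %), CH2Cl2, 0 → 23 °C; volatiles removed; n-BuLi, THF/hexane, −78 °C; (CH2O)n, −78 → 23 °C; aq. NH4Cl
Reagents that add atoms: trimethylaluminium, C[Al](C)C; formaldehyde (as paraformaldehyde), C=O; n-butyllithium, [Li]CCCC (its atoms appear in intermediate 20 only)
Why: Negishi zirconium-catalysed carboalumination: Me–Al adds syn and only to the terminal alkyne (the internal one reacts far more slowly), and the aluminate is hydroxymethylated with retention, which fixes the 2′E geometry.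

Step 11
Reactants: 21 (2E)-3-methyloct-2-en-6-yn-1-ol
Product: 23 (2E,6E)-7-iodo-3-methylocta-2,6-dien-1-ol, via bis-zirconated dienolate 22 (not isolated)
Conditions: Cp2Zr(H)Cl (3 equiv), THF, 50 °C; then I2, 0 °C; aq. work-up
Reagents that add atoms: chloridobis(cyclopentadienyl)hydridozirconium, [H][Zr](Cl)(C1C=CC=C1)C1C=CC=C1 (zirconium appears in intermediate 22 only); iodine, II
Why: Hydrozirconation–iodinolysis: H–Zr adds syn, excess reagent with warming should equilibrate zirconium to the less hindered methyl-bearing alkyne carbon, and iodinolysis with retention gives the (E)-2-iodoalkene; the trisubstituted alkene is inert and the hydroxyl only consumes one equivalent of hydride.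

Step 12
Reactants: 23 (2E,6E)-7-iodo-3-methylocta-2,6-dien-1-ol
Product: 24 (2E,6E)-1-bromo-7-iodo-3-methylocta-2,6-diene
Conditions: PBr3 (0.4 equiv), Et2O, −10 °C
Reagents that add atoms: phosphorus tribromide, BrP(Br)Br
Why: Conversion of a primary allylic alcohol into the bromide through its phosphite ester (SN2), which at low temperature should proceed without allylic transposition or loss of alkene geometry.

Step 13
Reactants: 24 (2E,6E)-1-bromo-7-iodo-3-methylocta-2,6-diene; 25 2-methylphenol
Product: 27 2-[(2E,6E)-7-iodo-3-methylocta-2,6-dien-1-yl]-6-methylphenol, via sodium 2-methylphenolate 26 (not isolated)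
Conditions: 25 (3 equiv), NaH, toluene, 23 °C; then 24, 23 °C
Reagents that add atoms: sodium hydride, [Na+].[H-] (sodium appears in intermediate 26 only)
Why: ortho-C-allylation of a sodium phenoxide in a non-polar solvent: the tight ion pair directs SN2 attack of the free ortho carbon on the allylic bromide, the alkenyl iodide is inert, and the phenol serves as the quinone at a lower oxidation level.

Step 14
Reactants: 14 methyl (2Z)-2-[(3R)-3-[(tert-butyldimethylsilyl)oxy]-4-methylpent-4-en-1-yl]-5-(4,4,5,5-tetramethyl-1,3,2-dioxaborolan-2-yl)pent-2-enoate; 27 2-[(2E,6E)-7-iodo-3-methylocta-2,6-dien-1-yl]-6-methylphenol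
Product: 28 methyl (2Z,6E,10E)-2-[(3R)-3-[(tert-butyldimethylsilyl)oxy]-4-methylpent-4-en-1-yl]-12-(2-hydroxy-3-methylphenyl)-6,10-dimethyldodeca-2,6,10-trienoate
Conditions: Pd(OAc)2 (5 mol %), RuPhos (10 mol %), K3PO4 (4 equiv), toluene/H2O (10:1), 80 °C, degassed
Reagents that add atoms: none
Why: Zerovalent palladium carrying the bulky biaryl phosphine inserts into the C–I bond of 27 with retention of the E geometry, phosphate/hydroxide turns the pinacol boronate of 14 into a four-coordinate borate that hands its unbranched primary alkyl group to palladium, and reductive elimination forms the C(sp3)–C(sp2) bond between C-8′ and C-7′. The closest known reaction type is the B-alkyl Suzuki–Miyaura coupling of primary alkyl pinacol boronates with alkenyl halides. No ring is closed and no stereocentre is created; the step only has to carry the (E)-iodoalkene geometry, the (Z)-enoate and the (R) silyloxy centre through unchanged, which holds because oxidative addition and reductive elimination are stereoretentive at sp2 carbon and the other two elements are not touched. Chemoselectivity rests on the design of 14: with the lactone still open there is no allylic ester of the isopropenyl group for palladium to ionise, so the alkenyl iodide is the only site of oxidative addition, and the methyl ester and silyl ether should withstand hot aqueous phosphate where a δ-lactone might not. β-Hydride elimination from the alkylpalladium intermediate should be outrun by reductive elimination with the large ligand, and boron sits two CH2 groups from the enoate, so no conjugate or allylic boron pathway can interfere.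

Step 15
Reactants: 28 methyl (2Z,6E,10E)-2-[(3R)-3-[(tert-butyldimethylsilyl)oxy]-4-methylpent-4-en-1-yl]-12-(2-hydroxy-3-methylphenyl)-6,10-dimethyldodeca-2,6,10-trienoate
Product: 30 (3Z,6R)-3-[(4E,8E)-10-(2-hydroxy-3-methylphenyl)-4,8-dimethyldeca-4,8-dien-1-ylidene]-6-(prop-1-en-2-yl)oxan-2-one, via desilylated hydroxy ester 29 (not isolated)
Conditions: Bu4NF (3 equiv), THF, 0 → 40 °C, under N2; aq. NH4Cl
Reagents that add atoms: none
Why: Fluoride desilylation followed by intramolecular transesterification (6-exo-trig lactonisation) of the freed C-14′ oxygen onto the methyl ester; no bond to the stereocentre or to the alkenes is broken, and the basic fluoride conditions avoid acid-induced chroman formation from the ortho-allylphenol.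

Step 16
Reactants: 30 (3Z,6R)-3-[(4E,8E)-10-(2-hydroxy-3-methylphenyl)-4,8-dimethyldeca-4,8-dien-1-ylidene]-6-(prop-1-en-2-yl)oxan-2-one
Product: 31 2-[(2E,6E)-3,7-dimethyl-10-[(3Z,6R)-2-oxo-6-(prop-1-en-2-yl)oxan-3-ylidene]deca-2,6-dien-1-yl]-6-methylcyclohexa-2,5-diene-1,4-dione
Conditions: ON(SO3K)2 (3 equiv), aq. KH2PO4, acetone, 23 °C
Reagents that add atoms: potassium nitrosodisulfonate, [K+].[K+].[O]N(S(=O)(=O)[O-])S(=O)(=O)[O-]
Why: Teuber oxidation: the nitroxide abstracts the phenolic hydrogen and a second equivalent oxygenates the free para position, so the 2,6-dialkylphenol should give only the para-quinone under near-neutral conditions that spare the alkenes and the lactone.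

**Compound list**

1 | 3-bromopropanoyl chloride | O=C(Cl)CCBr | starting material
2 | prop-1-en-2-ylmagnesium bromide | C=C(C)[Mg]Br | starting material
3 | prop-1-en-2-ylzinc chloride | C=C(C)[Zn]Cl | intermediate
4 | 5-bromo-2-methylpent-1-en-3-one | C=C(C)C(=O)CCBr | intermediate
5 | (3R)-5-bromo-2-methylpent-1-en-3-ol | C=C(C)[C@H](O)CCBr | intermediate
6 | tert-butyl{[(3R)-5-bromo-2-methylpent-1-en-3-yl]oxy}dimethylsilane | C=C(C)[C@H](O[Si](C)(C)C(C)(C)C)CCBr | intermediate
7 | methyl 2-[bis(2,2,2-trifluoroethoxy)phosphoryl]acetate | COC(=O)CP(=O)(OCC(F)(F)F)OCC(F)(F)F | starting material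
8 | sodium salt of 7 (sodium phosphonoacetate) | [Na+].COC(=O)[CH-]P(=O)(OCC(F)(F)F)OCC(F)(F)F | intermediate
9 | methyl (5R)-2-[bis(2,2,2-trifluoroethoxy)phosphoryl]-5-[(tert-butyldimethylsilyl)oxy]-6-methylhept-6-enoate (both C-2 epimers) | COC(=O)C(CC[C@@H](O[Si](C)(C)C(C)(C)C)C(C)=C)P(=O)(OCC(F)(F)F)OCC(F)(F)F | intermediate
10 | 3,3-diethoxyprop-1-ene | C=CC(OCC)OCC | starting material
11 | 2-(3,3-diethoxypropyl)-4,4,5,5-tetramethyl-1,3,2-dioxaborolane | CCOC(CCB1OC(C)(C)C(C)(C)O1)OCC | intermediate
12 | 3-(4,4,5,5-tetramethyl-1,3,2-dioxaborolan-2-yl)propanal | O=CCCB1OC(C)(C)C(C)(C)O1 | intermediate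
13 | potassium salt of 9 | [K+].COC(=O)[C-](CC[C@@H](O[Si](C)(C)C(C)(C)C)C(C)=C)P(=O)(OCC(F)(F)F)OCC(F)(F)F | intermediate
14 | methyl (2Z)-2-[(3R)-3-[(tert-butyldimethylsilyl)oxy]-4-methylpent-4-en-1-yl]-5-(4,4,5,5-tetramethyl-1,3,2-dioxaborolan-2-yl)pent-2-enoate | COC(=O)/C(CC[C@@H](O[Si](C)(C)C(C)(C)C)C(C)=C)=C\CCB1OC(C)(C)C(C)(C)O1 | intermediate
15 | pent-3-yn-1-ol | CC#CCCO | starting material
16 | pent-3-yn-1-yl 4-methylbenzenesulfonate | CC#CCCOS(=O)(=O)c1ccc(C)cc1 | intermediate
17 | lithium acetylide–ethane-1,2-diamine complex | [Li]C#C.NCCN | starting material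
18 | hepta-1,5-diyne | C#CCCC#CC | intermediate
19 | dimethyl[(1E)-2-methylhept-1-en-5-yn-1-yl]alumane | C[Al](C)/C=C(\C)CCC#CC | intermediate
20 | lithium butyl(dimethyl)[(1E)-2-methylhept-1-en-5-yn-1-yl]aluminate | [Li+].CCCC[Al-](C)(C)/C=C(\C)CCC#CC | intermediate
21 | (2E)-3-methyloct-2-en-6-yn-1-ol | OC/C=C(\C)CCC#CC | intermediate
22 | chloridobis(cyclopentadienyl)zirconium alkoxide of (2E,6E)-7-[chloridobis(cyclopentadienyl)zirconio]-3-methylocta-2,6-dien-1-ol (cyclopentadienyl rings drawn σ-bonded) | Cl[Zr](OC/C=C(\C)CC/C=C(\C)[Zr](Cl)(C1C=CC=C1)C1C=CC=C1)(C1C=CC=C1)C1C=CC=C1 | intermediate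
23 | (2E,6E)-7-iodo-3-methylocta-2,6-dien-1-ol | OC/C=C(\C)CC/C=C(\C)I | intermediate
24 | (2E,6E)-1-bromo-7-iodo-3-methylocta-2,6-diene | BrC/C=C(\C)CC/C=C(\C)I | intermediate
25 | 2-methylphenol | Cc1ccccc1O | starting material
26 | sodium 2-methylphenolate | [Na+].Cc1ccccc1[O-] | intermediate
27 | 2-[(2E,6E)-7-iodo-3-methylocta-2,6-dien-1-yl]-6-methylphenol | Cc1cccc(C/C=C(\C)CC/C=C(\C)I)c1O | intermediate
28 | methyl (2Z,6E,10E)-2-[(3R)-3-[(tert-butyldimethylsilyl)oxy]-4-methylpent-4-en-1-yl]-12-(2-hydroxy-3-methylphenyl)-6,10-dimethyldodeca-2,6,10-trienoate | COC(=O)/C(CC[C@@H](O[Si](C)(C)C(C)(C)C)C(C)=C)=C\CC/C(C)=C/CC/C(C)=C/Cc1cccc(C)c1O | intermediate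
29 | methyl (2Z,6E,10E)-2-[(3R)-3-hydroxy-4-methylpent-4-en-1-yl]-12-(2-hydroxy-3-methylphenyl)-6,10-dimethyldodeca-2,6,10-trienoate | COC(=O)/C(CC[C@@H](O)C(C)=C)=C\CC/C(C)=C/CC/C(C)=C/Cc1cccc(C)c1O | intermediate
30 | (3Z,6R)-3-[(4E,8E)-10-(2-hydroxy-3-methylphenyl)-4,8-dimethyldeca-4,8-dien-1-ylidene]-6-(prop-1-en-2-yl)oxan-2-one | C=C(C)[C@H]1CC/C(=C/CC/C(C)=C/CC/C(C)=C/Cc2cccc(C)c2O)C(=O)O1 | intermediate
31 | 2-[(2E,6E)-3,7-dimethyl-10-[(3Z,6R)-2-oxo-6-(prop-1-en-2-yl)oxan-3-ylidene]deca-2,6-dien-1-yl]-6-methylcyclohexa-2,5-diene-1,4-dione | C=C(C)[C@H]1CC/C(=C/CC/C(C)=C/CC/C(C)=C/CC2=CC(=O)C=C(C)C2=O)C(=O)O1 | target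

**Count**

Total step count: 16.
Longest linear sequence: 9 steps (steps 8, 9, 10, 11, 12, 13, 14, 15, 16).

**Three steps most likely to fail**

Step 14. The transfer of the primary alkyl group from the pinacol boronate to palladium may be slow, so that protodeboronation, β-hydride elimination and saponification of the (Z)-enoate in the hot basic medium compete with the coupling. The fallback sets out from 10 and 27 and comes back to the route at 28; it makes the same bond with a small, robust B-alkyl-9-BBN partner at room temperature and moves the union of the halves to the olefination. Acetal 10 is hydroborated with (9-BBN-H)2 in THF to 9-(3,3-diethoxypropyl)-9-borabicyclo[3.3.1]nonane F1, which is coupled in the same flask with 27 [PdCl2(dppf), Ph3As, Cs2CO3, DMF/H2O, 23 °C] to give 2-[(2E,6E)-10,10-diethoxy-3,7-dimethyldeca-2,6-dien-1-yl]-6-methylphenol F2. Dilute aqueous acid in THF at 23 °C should free (4E,8E)-10-(2-hydroxy-3-methylphenyl)-4,8-dimethyldeca-4,8-dienal F3, and the Still–Gennari olefination of F3 with the potassium salt 13 of phosphonate 9 (one extra equivalent of KN(SiMe3)2 for the phenol) should give 28.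

Step 13. O-allylation, para C-allylation and double allylation of the ambident phenoxide may compete with the wanted ortho C-allylation and erode the material from the six-step right half. The fallback sets out from 24 and comes back at 27; it fixes the position of the new bond by a carbon–halogen bond. Commercial 2-bromo-6-methylphenol is protected (MOMCl, i-Pr2NEt, CH2Cl2) as 1-bromo-2-(methoxymethoxy)-3-methylbenzene F4 and converted with Mg in THF into bromo[2-(methoxymethoxy)-3-methylphenyl]magnesium F5. Allylation of F5 by 24 under catalysis by CuI (5 mol %) at −20 °C should give 1-[(2E,6E)-7-iodo-3-methylocta-2,6-dien-1-yl]-2-(methoxymethoxy)-3-methylbenzene F6, and HCl in MeOH at 23 °C removes the acetal to give 27.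

Step 7. The Z selectivity of the olefination may erode with the α-branched phosphonate, and the β-boryl aldehyde may enolise and self-condense under the basic conditions. The fallback sets out from 6, 7 and 12 and comes back at 14; it fixes the geometry by a stereoretentive cross-coupling instead of by the olefination. Phosphonate 7 is brominated through its sodium salt 8 with N-bromosuccinimide to methyl 2-bromo-2-[bis(2,2,2-trifluoroethoxy)phosphoryl]acetate F7. Its Horner–Wadsworth–Emmons reaction with 12 (t-BuOK, 18-crown-6, THF, −78 °C) should give methyl (2E)-2-bromo-5-(4,4,5,5-tetramethyl-1,3,2-dioxaborolan-2-yl)pent-2-enoate F8, in which the chain is cis to the ester. Zinc insertion into bromide 6 (Zn, LiCl, THF, 40 °C) gives bromo[(3R)-3-[(tert-butyldimethylsilyl)oxy]-4-methylpent-4-en-1-yl]zinc F9, and a base-free Negishi coupling of F8 with F9 [Pd(OAc)2, SPhos, THF, 23 °C] replaces bromine with retention and leaves the boronate untouched, giving 14.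

**Further compounds**

F1 | step 14 | 9-(3,3-diethoxypropyl)-9-borabicyclo[3.3.1]nonane | CCOC(CCB1C2CCCC1CCC2)OCC
F2 | step 14 | 2-[(2E,6E)-10,10-diethoxy-3,7-dimethyldeca-2,6-dien-1-yl]-6-methylphenol | CCOC(CC/C(C)=C/CC/C(C)=C/Cc1cccc(C)c1O)OCC
F3 | step 14 | (4E,8E)-10-(2-hydroxy-3-methylphenyl)-4,8-dimethyldeca-4,8-dienal | O=CCC/C(C)=C/CC/C(C)=C/Cc1cccc(C)c1O
F4 | step 13 | 1-bromo-2-(methoxymethoxy)-3-methylbenzene | COCOc1c(C)cccc1Br
F5 | step 13 | bromo[2-(methoxymethoxy)-3-methylphenyl]magnesium | COCOc1c(C)cccc1[Mg]Br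
F6 | step 13 | 1-[(2E,6E)-7-iodo-3-methylocta-2,6-dien-1-yl]-2-(methoxymethoxy)-3-methylbenzene | COCOc1c(C)cccc1C/C=C(\C)CC/C=C(\C)I
F7 | step 7 | methyl 2-bromo-2-[bis(2,2,2-trifluoroethoxy)phosphoryl]acetate | COC(=O)C(Br)P(=O)(OCC(F)(F)F)OCC(F)(F)F
F8 | step 7 | methyl (2E)-2-bromo-5-(4,4,5,5-tetramethyl-1,3,2-dioxaborolan-2-yl)pent-2-enoate | COC(=O)/C(Br)=C\CCB1OC(C)(C)C(C)(C)O1
F9 | step 7 | bromo[(3R)-3-[(tert-butyldimethylsilyl)oxy]-4-methylpent-4-en-1-yl]zinc | Br[Zn]CC[C@@H](O[Si](C)(C)C(C)(C)C)C(C)=C
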